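**Retrosynthetic overview**

- The target is (2R)-1-(3,5-dihydroxyphenyl)tridecan-2-yl acetate. The strategy rests on the acetoxy carbon C2, which lies between the benzylic carbon C1 on the resorcinol ring A and C3 of the undecyl chain: an aryl–CH2–CH(O)–alkyl unit, i.e. an arene, a two-carbon vinyl unit and an alkyl group.
- The acetate and both benzyl ethers are removed, and the C2–O bond is traced back to a C2–B bond (oxidation with retention), giving the secondary pinacol boronate 9.
- In 9 the ring A–C1 and C2–C3 bonds are cut in one operation: vinyllithium, undecylboronic ester 3 and aryl triflate 5 are joined by an enantioselective palladium-catalysed conjunctive coupling.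
- The three partners come from hydroboration of 1-undecene, triflation of 3,5-bis(benzyloxy)phenol and tin–lithium exchange on tetravinyltin.
- No ring is formed anywhere in the route; ring A is bought intact.

Key step: step 4

Assumption: the (Rp,Rp) ligand is taken to give the 2R boronate, by analogy with the parent coupling of a primary alkyl migrating group with a simple aryl triflate. The sense is to be checked on alcohol 10 (Mosher esters), and the (Sp,Sp) ligand would be used if the opposite sense were found.

**Route**

Step 1
Reactants: 1 1-undecene; 2 pinacolborane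
Product: 3 2-undecyl-4,4,5,5-tetramethyl-1,3,2-dioxaborolane
Conditions: RhCl(PPh3)3 (1 mol%), CH2Cl2, rt
Reagents that add atoms: none
Why: Rhodium-catalysed hydroboration of a terminal alkene with pinacolborane places boron on the terminal carbon (anti-Markovnikov) and gives the primary alkyl pinacol boronate without creating a stereocentre.

Step 2
Reactants: 4 3,5-bis(benzyloxy)phenol
Product: 5 3,5-bis(benzyloxy)phenyl trifluoromethanesulfonate
Conditions: Tf2O, pyridine, CH2Cl2, 0 °C
Reagents that add atoms: trifluoromethanesulfonic anhydride (Tf2O), O=S(=O)(OS(=O)(=O)C(F)(F)F)C(F)(F)F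
Why: O-sulfonylation of a phenol with triflic anhydride and pyridine is the standard aryl triflate synthesis, and the benzyl ethers are inert to it.

Step 3
Reactants: 6 tetravinyltin
Product: 7 vinyllithium (collected as the solid under argon, dissolved in Et2O and titrated)
Conditions: n-BuLi (just under 4 equiv), pentane, rt; filter, wash with pentane
Reagents that add atoms: n-butyllithium, [Li]CCCC
Why: Tin–lithium exchange is driven towards the more stable sp2 organolithium, which precipitates from pentane free of lithium halide while tetrabutyltin stays in solution; the slight deficit of n-butyllithium keeps butyl groups off boron in step 4.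

Step 4
Reactants: 3 2-undecyl-4,4,5,5-tetramethyl-1,3,2-dioxaborolane; 7 vinyllithium; 5 3,5-bis(benzyloxy)phenyl trifluoromethanesulfonate
Product: 9 2-[(2R)-1-[3,5-bis(benzyloxy)phenyl]tridecan-2-yl]-4,4,5,5-tetramethyl-1,3,2-dioxaborolane, via lithium ethenyl(undecyl)(pinacolato)borate 8 (not isolated)
Conditions: 3, 7 (1.0 equiv), Et2O, 0 °C → rt, then evaporate; 5 (1.1 equiv), Pd(OAc)2 (2 mol%), (Rp,Rp)-Mandyphos [1,1′-bis(di-3,5-xylylphosphino)-2,2′-bis[(S)-α-(dimethylamino)benzyl]ferrocene] (2.4 mol%), THF, 60 °C
Reagents that add atoms: none
Why: Zerovalent palladium adds oxidatively to the C–OTf bond of 5, and the resulting cationic aryl complex of divalent palladium, whose triflate is only weakly bound, takes up the vinyl π-bond of the four-coordinate boronate 8. This binding triggers a 1,2-metallate shift in which the undecyl group moves from boron to the α-carbon anti to palladium (C2–C3 bond) while the Pd–C bond forms at the terminal carbon, and reductive elimination then joins ring A to C1 and returns zerovalent palladium. The step is the known palladium-catalysed enantioselective conjunctive cross-coupling of vinylboron ate complexes with aryl triflates, applied here to a primary alkyl migrating group and an unhindered meta-disubstituted aryl triflate, and it closes no ring. The C2 stereocentre is set by enantioface selection of the bound vinyl group under control of the chiral bisphosphine on palladium, the (Rp,Rp) ligand being expected to give the 2R boronate. The conjunctive path has to outrun direct vinyl transfer to the aryl group (Suzuki-type) and β-hydride elimination. That is secured by the halide-free medium and non-coordinating triflate, by the coordinatively saturated boron of 8 with its unhindered terminal vinyl group and readily migrating primary alkyl group, and by the wide-bite-angle ligand that speeds reductive elimination; the benzyl ethers are inert.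

Step 5
Reactants: 9 2-[(2R)-1-[3,5-bis(benzyloxy)phenyl]tridecan-2-yl]-4,4,5,5-tetramethyl-1,3,2-dioxaborolane
Product: 10 (2R)-1-[3,5-bis(benzyloxy)phenyl]tridecan-2-ol
Conditions: 30% H2O2, 3 M aq. NaOH, THF, 0 °C → rt
Reagents that add atoms: hydrogen peroxide, OO
Why: Alkaline peroxide oxidation of the C–B bond goes by hydroperoxide addition to boron and 1,2-migration of C2 from boron to oxygen with retention, so the R configuration from step 4 is carried into the carbinol.

Step 6
Reactants: 10 (2R)-1-[3,5-bis(benzyloxy)phenyl]tridecan-2-ol
Product: 11 (2R)-1-[3,5-bis(benzyloxy)phenyl]tridecan-2-yl acetate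
Conditions: Ac2O, Et3N, DMAP (cat.), CH2Cl2, 0 °C → rt
Reagents that add atoms: acetic anhydride, CC(=O)OC(C)=O
Why: DMAP-catalysed acylation of the secondary alcohol (nucleophilic catalysis through the N-acetylpyridinium ion) leaves the C2–O bond untouched, so the configuration is retained.

Step 7
Reactants: 11 (2R)-1-[3,5-bis(benzyloxy)phenyl]tridecan-2-yl acetate
Product: 12 (2R)-1-(3,5-dihydroxyphenyl)tridecan-2-yl acetate
Conditions: H2 (1 atm), 10% Pd/C (palladium on carbon), EtOAc, rt
Reagents that add atoms: none
Why: Catalytic hydrogenolysis cleaves the two benzylic C–O bonds of the aryl benzyl ethers, whereas the acetate at C2 is homobenzylic, not benzylic, and is inert in neutral ethyl acetate, so neither acyl loss nor epimerisation is expected.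

**Compound list**

1 | 1-undecene | C=CCCCCCCCCC | starting material
2 | pinacolborane (4,4,5,5-tetramethyl-1,3,2-dioxaborolane) | B1OC(C)(C)C(C)(C)O1 | starting material
3 | 2-undecyl-4,4,5,5-tetramethyl-1,3,2-dioxaborolane | CCCCCCCCCCCB1OC(C)(C)C(C)(C)O1 | intermediate
4 | 3,5-bis(benzyloxy)phenol | Oc1cc(OCc2ccccc2)cc(OCc2ccccc2)c1 | starting material
5 | 3,5-bis(benzyloxy)phenyl trifluoromethanesulfonate | O=S(=O)(Oc1cc(OCc2ccccc2)cc(OCc2ccccc2)c1)C(F)(F)F | intermediate
6 | tetravinyltin (tetraethenylstannane) | C=C[Sn](C=C)(C=C)C=C | starting material
7 | vinyllithium | [Li]C=C | intermediate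
8 | lithium ethenyl(undecyl)(pinacolato)borate | [Li+].CCCCCCCCCCC[B-]1(C=C)OC(C)(C)C(C)(C)O1 | intermediate
9 | 2-[(2R)-1-[3,5-bis(benzyloxy)phenyl]tridecan-2-yl]-4,4,5,5-tetramethyl-1,3,2-dioxaborolane | CCCCCCCCCCC[C@H](Cc1cc(OCc2ccccc2)cc(OCc2ccccc2)c1)B1OC(C)(C)C(C)(C)O1 | intermediate
10 | (2R)-1-[3,5-bis(benzyloxy)phenyl]tridecan-2-ol | CCCCCCCCCCC[C@H](Cc1cc(OCc2ccccc2)cc(OCc2ccccc2)c1)O | intermediate
11 | (2R)-1-[3,5-bis(benzyloxy)phenyl]tridecan-2-yl acetate | CCCCCCCCCCC[C@H](Cc1cc(OCc2ccccc2)cc(OCc2ccccc2)c1)OC(C)=O | intermediate
12 | (2R)-1-(3,5-dihydroxyphenyl)tridecan-2-yl acetate (CNP0241330.1) | CCCCCCCCCCC[C@H](Cc1cc(O)cc(O)c1)OC(C)=O | target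

**Step count**

Total steps: 7. Longest linear sequence: 5 (steps 1, 4, 5, 6, 7; the branches through step 2 or step 3 are equally long).

**Steps most likely to fail**

1. Step 4. The risk is poor enantioface selection at the vinyl ate complex, or diversion of the arylpalladium intermediate into direct vinyl transfer or β-hydride elimination. The fallback sets out from triflate 5 and returns to the route at alcohol 10, replacing steps 4 and 5. Stille allylation of 5 (allyltributylstannane, Pd(PPh3)4, LiCl, dioxane, reflux) should give 1-allyl-3,5-bis(benzyloxy)benzene F1. Epoxidation with mCPBA (NaHCO3, CH2Cl2) should give racemic 2-[3,5-bis(benzyloxy)benzyl]oxirane F2. Hydrolytic kinetic resolution (0.55 equiv H2O) uses the (salen)Co(OAc) complex of trivalent cobalt, salen being N,N′-bis(3,5-di-tert-butylsalicylidene)-trans-1,2-cyclohexanediamine, in the enantiomer that leaves the S epoxide unreacted; it should give (2S)-2-[3,5-bis(benzyloxy)benzyl]oxirane F3. Opening of F3 at its terminal carbon with decylmagnesium bromide and catalytic CuBr·SMe2 (THF, −40 → 0 °C) leaves the stereocentre untouched and should deliver 10.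

2. Step 3. The risk is incomplete tin–lithium exchange, carry-over of butyllithium, or loss of titre while the pyrophoric solid is handled, which would put butyl in place of vinyl on boron or leave 3 unconverted. The fallback sets out from boronate 3 and returns at boronate 9. Commercial vinylmagnesium chloride is added to 3 in THF/DMSO in the presence of NaOTf, which removes chloride and promotes ate formation, to give sodium ethenyl(undecyl)(pinacolato)borate F4. F4 is then coupled with 5 under the Pd(OAc)2/(Rp,Rp)-Mandyphos conditions of step 4.

3. Step 7. The risk is stalling of the hydrogenolysis after one benzyl ether through poisoning of the catalyst by carried-over phosphine, tin or boron residues, or ring saturation on forcing. The fallback sets out from 11 and returns at 12. Lewis-acid debenzylation with BCl3 and pentamethylbenzene as cation scavenger (CH2Cl2, −78 °C) should free both phenols while the secondary acetate survives at low temperature; no new compound is made on the way (F0).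

**Further compounds**

F1 | step 4 | 1-allyl-3,5-bis(benzyloxy)benzene | C=CCc1cc(OCc2ccccc2)cc(OCc2ccccc2)c1
F2 | step 4 | racemic 2-[3,5-bis(benzyloxy)benzyl]oxirane | C1OC1Cc1cc(OCc2ccccc2)cc(OCc2ccccc2)c1
F3 | step 4 | (2S)-2-[3,5-bis(benzyloxy)benzyl]oxirane | C1[C@H](Cc2cc(OCc3ccccc3)cc(OCc3ccccc3)c2)O1
F4 | step 3 | sodium ethenyl(undecyl)(pinacolato)borate | [Na+].CCCCCCCCCCC[B-]1(C=C)OC(C)(C)C(C)(C)O1
F0 | step 7 | none | none
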